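1. Retrosynthesis: the eleven O–CH3 and four O–carbamoyl bonds are cut last, then the two C4–O bonds of rings C and G, then the six diaryl ether C–O bonds one by one from the G end, each between the bridging oxygen (kept on the crowded, doubly ortho-oxygenated carbon) and the less hindered carbon of the next ring.
2. Forward: the chain grows from ring A to ring G. 2,4,6-Trimethoxyphenol is O-arylated under Cu catalysis by a bromobenzaldehyde, the formyl group is turned into the next phenol by Dakin oxidation, and this two-step cycle runs five times (rings B to F); ring G enters as 1,3-bis(benzyloxy)-5-bromobenzene.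
3. Rings C and G carry benzyl ethers during chain growth, because a carbamate next to the ring C phenoxide could migrate; hydrogenolysis and fourfold carbamoylation then give the 4,4'-dideoxy tetracarbamate.
4. Enabling feature: C4 of ring C and C4 of ring G each carry H between the oxygen-bearing carbons C3 and C5, so once those four oxygens are carbamates only these two C–H bonds lie between two strong directing groups. Every other oxygen of the target is delivered by a building block.
5. Double lithiation, borylation and oxidation installs both hydroxyls; LiAlH4 then removes the carbamates and BBr3 the methyl ethers.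
6. Stereochemistry: the target is achiral and has no stereocentre, so none has to be set.

Key step: step 16

Remark: rings are lettered A to G from the 2,4,6-trioxygenated phenyl end, and on rings B to G the carbon bearing the ether oxygen towards ring A is C1 (rings B, D and F are bridged at C1 and C4, rings C and E at C1 and C6); methyl ethers are the spectator groups and benzyl ethers hold the place of the carbamates.

Step 1
Reactants: 1 2,4,6-trimethoxybenzaldehyde
Product: 3 2,4,6-trimethoxyphenol, via aryl formate 2 (not isolated)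
Conditions: mCPBA, CH2Cl2, 0 °C to rt; then K2CO3 (cat.), MeOH, rt
Reagents that add atoms: mCPBA (3-chloroperoxybenzoic acid), OOC(=O)c1cccc(Cl)c1
Why: Baeyer–Villiger oxidation of an electron-rich benzaldehyde (Dakin-type), in which the trimethoxyphenyl group migrates to oxygen in the peracid adduct and the formate is methanolysed to the phenol.

Step 2
Reactants: 3 2,4,6-trimethoxyphenol; 4 4-bromo-2,6-dimethoxybenzaldehyde
Product: 5 A–B aldehyde [2,6-dimethoxy-4-(2,4,6-trimethoxyphenoxy)benzaldehyde]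
Conditions: CuI (10 mol%), picolinic acid (20 mol%), K3PO4, DMSO, 90 °C, argon
Reagents that add atoms: none
Why: Ullmann-type Cu-catalysed diaryl ether synthesis in which the para-formyl group activates the unhindered bromide and the picolinic acid ligand system, developed for 2,6-disubstituted phenols, carries the crowded phenoxide.

Step 3
Reactants: 5 A–B aldehyde
Product: 7 A–B phenol [2,6-dimethoxy-4-(2,4,6-trimethoxyphenoxy)phenol], via aryl formate 6 (not isolated)
Conditions: mCPBA, CH2Cl2, 0 °C to rt; then K2CO3 (cat.), MeOH, rt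
Reagents that add atoms: mCPBA (3-chloroperoxybenzoic acid), OOC(=O)c1cccc(Cl)c1
Why: Dakin-type Baeyer–Villiger oxidation, in which the 2,6-dimethoxy-4-aryloxyphenyl group migrates and formate methanolysis turns the formyl carbon of ring B into the oxygen that will bridge to ring C.

Step 4
Reactants: 8 1,3-bis(benzyloxy)-5-bromobenzene
Product: 10 2,4-bis(benzyloxy)-6-bromobenzaldehyde, via iminium chloride 9 (not isolated)
Conditions: POCl3, DMF, 0 °C to 90 °C; then H2O
Reagents that add atoms: N,N-dimethylformamide, CN(C)C=O (formyl carbon); water, O (formyl oxygen)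
Why: Vilsmeier–Haack formylation of a 3,5-dialkoxybromobenzene, in which the chloroiminium electrophile attacks the carbon next to bromine (para to one benzyloxy group and ortho to the other) in preference to the more crowded carbon between the two benzyloxy groups, and hydrolysis of iminium salt 9 releases the aldehyde.

Step 5
Reactants: 7 A–B phenol; 10 2,4-bis(benzyloxy)-6-bromobenzaldehyde
Product: 11 A–C aldehyde [2,4-bis(benzyloxy)-6-[2,6-dimethoxy-4-(2,4,6-trimethoxyphenoxy)phenoxy]benzaldehyde]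
Conditions: CuI (10 mol%), picolinic acid (20 mol%), K3PO4, DMSO, 90 °C, argon
Reagents that add atoms: none
Why: Ullmann-type Cu-catalysed etherification of a 2,6-dimethoxyphenoxide with a bromide activated by its ortho-formyl group, run with benzyl ethers on ring C so that the phenoxide later generated next to C5–O cannot trigger a carbamoyl shift.

Step 6
Reactants: 11 A–C aldehyde
Product: 13 A–C phenol [2,4-bis(benzyloxy)-6-[2,6-dimethoxy-4-(2,4,6-trimethoxyphenoxy)phenoxy]phenol], via aryl formate 12 (not isolated)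
Conditions: mCPBA, CH2Cl2, 0 °C to rt; then K2CO3 (cat.), MeOH, rt
Reagents that add atoms: mCPBA (3-chloroperoxybenzoic acid), OOC(=O)c1cccc(Cl)c1
Why: Dakin-type Baeyer–Villiger oxidation of a benzaldehyde flanked by an aryloxy and a benzyloxy group, whose electron-rich ring migrates readily, so that the formyl carbon becomes the C6 oxygen of ring C.

Step 7
Reactants: 13 A–C phenol; 4 4-bromo-2,6-dimethoxybenzaldehyde
Product: 14 A–D aldehyde (ring D: 3,5-dimethoxy with CHO at C4)
Conditions: CuI (10 mol%), picolinic acid (20 mol%), K3PO4, DMSO, 90 °C, argon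
Reagents that add atoms: none
Why: Ullmann-type Cu-catalysed diaryl ether synthesis between the hindered ring C phenoxide and the para-formyl-activated, unhindered bromide, the same pairing as in step 2.

Step 8
Reactants: 14 A–D aldehyde
Product: 16 A–D phenol (OH at C4 of ring D), via aryl formate 15 (not isolated)
Conditions: mCPBA, CH2Cl2, 0 °C to rt; then K2CO3 (cat.), MeOH, rt
Reagents that add atoms: mCPBA (3-chloroperoxybenzoic acid), OOC(=O)c1cccc(Cl)c1
Why: Dakin-type Baeyer–Villiger oxidation with migration of the 2,6-dimethoxy-4-aryloxyphenyl group and formate methanolysis, as in step 3.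

Step 9
Reactants: 16 A–D phenol; 17 2-bromo-4,6-dimethoxybenzaldehyde
Product: 18 A–E aldehyde (ring E: 3,5-dimethoxy with CHO at C6)
Conditions: CuI (10 mol%), picolinic acid (20 mol%), K3PO4, DMSO, 90 °C, argon
Reagents that add atoms: none
Why: Ullmann-type Cu-catalysed etherification of a 2,6-dimethoxyphenoxide with an ortho-formyl-activated bromide, the same pairing as in step 5.

Step 10
Reactants: 18 A–E aldehyde
Product: 20 A–E phenol (OH at C6 of ring E), via aryl formate 19 (not isolated)
Conditions: mCPBA, CH2Cl2, 0 °C to rt; then K2CO3 (cat.), MeOH, rt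
Reagents that add atoms: mCPBA (3-chloroperoxybenzoic acid), OOC(=O)c1cccc(Cl)c1
Why: Dakin-type Baeyer–Villiger oxidation of an ortho-aryloxy, ortho-methoxy benzaldehyde, as in step 6.

Step 11
Reactants: 20 A–E phenol; 4 4-bromo-2,6-dimethoxybenzaldehyde
Product: 21 A–F aldehyde (ring F: 3,5-dimethoxy with CHO at C4)
Conditions: CuI (10 mol%), picolinic acid (20 mol%), K3PO4, DMSO, 90 °C, argon
Reagents that add atoms: none
Why: Ullmann-type Cu-catalysed diaryl ether synthesis of a hindered phenoxide with the para-formyl-activated bromide, as in steps 2 and 7.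

Step 12
Reactants: 21 A–F aldehyde
Product: 23 A–F phenol (OH at C4 of ring F), via aryl formate 22 (not isolated)
Conditions: mCPBA, CH2Cl2, 0 °C to rt; then K2CO3 (cat.), MeOH, rt
Reagents that add atoms: mCPBA (3-chloroperoxybenzoic acid), OOC(=O)c1cccc(Cl)c1
Why: Dakin-type Baeyer–Villiger oxidation with aryl migration and formate methanolysis, as in steps 3 and 8.

Step 13
Reactants: 23 A–F phenol; 8 1,3-bis(benzyloxy)-5-bromobenzene
Product: 24 heptamer tetrabenzyl ether (benzyloxy at C3 and C5 of rings C and G; eleven methyl ethers)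
Conditions: CuI (20 mol%), picolinic acid (40 mol%), K3PO4, DMSO, 100 °C, argon, excess 8
Reagents that add atoms: none
Why: Ullmann-type Cu-catalysed diaryl ether synthesis with an unactivated but unhindered aryl bromide used in excess, for which the picolinic acid ligand system is suited because it was developed for 2,6-disubstituted phenoxides.

Step 14
Reactants: 24 heptamer tetrabenzyl ether
Product: 25 heptamer tetraphenol (free OH at C3 and C5 of rings C and G)
Conditions: H2 (1 atm), 10% Pd/C, THF–MeOH, rt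
Reagents that add atoms: none
Why: Catalytic hydrogenolysis of benzyl aryl ethers, which leaves methyl ethers and diaryl ethers untouched and has no halide or carbonyl group left to reduce.

Step 15
Reactants: 25 heptamer tetraphenol; 26 diethylcarbamoyl chloride (4 equiv consumed in all)
Product: 27 4,4'-dideoxy heptamer tetrakis(diethylcarbamate) (carbamates at C3 and C5 of rings C and G; eleven methyl ethers)
Conditions: 26 (5 equiv), K2CO3 (6 equiv), MeCN, reflux
Reagents that add atoms: diethylcarbamoyl chloride (equivalents two to four of 26), CCN(CC)C(Cl)=O.CCN(CC)C(Cl)=O.CCN(CC)C(Cl)=O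
Why: Fourfold O-carbamoylation of the resorcinol-type phenoxides, one molecule of the carbamoyl chloride per hydroxyl, which is the standard preparation of aryl O-carbamates and places a directing group on both sides of each C4–H.

Step 16
Reactants: 27 4,4'-dideoxy heptamer tetrakis(diethylcarbamate)
Product: 30 heptamer diol (new OH at C4 of rings C and G; four carbamates kept), via dilithio species 28 (not isolated), via bis(dimethyl boronate) 29 (not isolated)
Conditions: sBuLi (3 equiv), TMEDA (3 equiv), THF, −78 °C; B(OMe)3, −78 °C to 0 °C; then AcOH, 30% H2O2, 0 °C to rt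
Reagents that add atoms: hydrogen peroxide, OO
Why: Each pair of carbamate carbonyls (on C3–O and C5–O of ring C and of ring G) pre-complexes sBuLi·TMEDA and delivers it to the C4–H between them, the two aryllithium centres of 28 add to B(OMe)3, and hydrogen peroxide induces a 1,2-shift of each aryl group from boron to oxygen, which forms the C4–O bonds of rings C and G. The closest known reaction type is the directed ortho-metalation of aryl O-carbamates with borate trapping and oxidation to phenols, including 2-lithiation of 1,3-bis(carbamoyloxy)benzenes. No ring is closed and no stereocentre is formed. The step needs site selectivity among fifteen aryl C–H bonds; it is secured because only the two target carbons lie between two OCONEt2 groups, the strongest oxygen-based directors, whereas every other C–H is flanked by at most one carbamate or only by weakly coordinating methoxy and aryloxy groups. Holding the dianion at −78 °C until the borate quench suppresses the anionic ortho-Fries shift, and the acidic peroxide oxidation keeps the carbamates from moving onto the new hydroxyl.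

Step 17
Reactants: 30 heptamer diol
Product: 31 undeca-O-methyl heptamer (3,4,5-trihydroxy on rings C and G)
Conditions: LiAlH4, THF, 0 °C to reflux; then 1 M HCl, argon
Reagents that add atoms: none
Why: Reductive cleavage of aryl O-carbamates by hydride addition to the carbonyl and loss of aryloxide, chosen over hot alkali because the 3,4,5-trihydroxyphenyl units it uncovers are air-sensitive as phenoxides and are released here only on acidic work-up under argon.

Step 18
Reactants: 31 undeca-O-methyl heptamer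
Product: 32 CNP0351377.0 (target)
Conditions: BBr3 (excess), CH2Cl2, −78 °C to rt; then MeOH, H2O; argon
Reagents that add atoms: none
Why: Lewis acid cleavage of aryl methyl ethers (BBr3 demethylation), in which bromide attacks the methyl group of each boron–ether adduct while the diaryl ether bonds, which offer no carbon open to substitution, stay intact.

**Compound list**
1 | 2,4,6-trimethoxybenzaldehyde | COc1cc(OC)c(C=O)c(OC)c1 | starting material
2 | 2,4,6-trimethoxyphenyl formate | COc1cc(OC)c(OC=O)c(OC)c1 | intermediate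
3 | 2,4,6-trimethoxyphenol (ring A) | COc1cc(OC)c(O)c(OC)c1 | intermediate
4 | 4-bromo-2,6-dimethoxybenzaldehyde (source of rings B, D and F) | COc1cc(Br)cc(OC)c1C=O | starting material
5 | A–B aldehyde: 2,6-dimethoxy-4-(2,4,6-trimethoxyphenoxy)benzaldehyde | COc1cc(OC)c(Oc2cc(OC)c(C=O)c(OC)c2)c(OC)c1 | intermediate
6 | A–B formate: 2,6-dimethoxy-4-(2,4,6-trimethoxyphenoxy)phenyl formate | COc1cc(OC)c(Oc2cc(OC)c(OC=O)c(OC)c2)c(OC)c1 | intermediate
7 | A–B phenol: 2,6-dimethoxy-4-(2,4,6-trimethoxyphenoxy)phenol | COc1cc(OC)c(Oc2cc(OC)c(O)c(OC)c2)c(OC)c1 | intermediate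
8 | 1,3-bis(benzyloxy)-5-bromobenzene (source of rings C and G) | Brc1cc(OCc2ccccc2)cc(OCc2ccccc2)c1 | starting material
9 | N-[2,4-bis(benzyloxy)-6-bromobenzylidene]-N-methylmethanaminium chloride | C[N+](C)=Cc1c(Br)cc(OCc2ccccc2)cc1OCc1ccccc1.[Cl-] | intermediate
10 | 2,4-bis(benzyloxy)-6-bromobenzaldehyde | O=Cc1c(Br)cc(OCc2ccccc2)cc1OCc1ccccc1 | intermediate
11 | A–C aldehyde: 2,4-bis(benzyloxy)-6-[2,6-dimethoxy-4-(2,4,6-trimethoxyphenoxy)phenoxy]benzaldehyde | COc1cc(OC)c(Oc2cc(OC)c(Oc3cc(OCc4ccccc4)cc(OCc4ccccc4)c3C=O)c(OC)c2)c(OC)c1 | intermediate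
12 | A–C formate: formate ester of phenol 13 | COc1cc(OC)c(Oc2cc(OC)c(Oc3cc(OCc4ccccc4)cc(OCc4ccccc4)c3OC=O)c(OC)c2)c(OC)c1 | intermediate
13 | A–C phenol: 2,4-bis(benzyloxy)-6-[2,6-dimethoxy-4-(2,4,6-trimethoxyphenoxy)phenoxy]phenol | COc1cc(OC)c(Oc2cc(OC)c(Oc3cc(OCc4ccccc4)cc(OCc4ccccc4)c3O)c(OC)c2)c(OC)c1 | intermediate
14 | A–D aldehyde: 4-{2,4-bis(benzyloxy)-6-[2,6-dimethoxy-4-(2,4,6-trimethoxyphenoxy)phenoxy]phenoxy}-2,6-dimethoxybenzaldehyde | COc1cc(OC)c(Oc2cc(OC)c(Oc3cc(OCc4ccccc4)cc(OCc4ccccc4)c3Oc3cc(OC)c(C=O)c(OC)c3)c(OC)c2)c(OC)c1 | intermediate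
15 | A–D formate: formate ester of phenol 16 | COc1cc(OC)c(Oc2cc(OC)c(Oc3cc(OCc4ccccc4)cc(OCc4ccccc4)c3Oc3cc(OC)c(OC=O)c(OC)c3)c(OC)c2)c(OC)c1 | intermediate
16 | A–D phenol: tetramer with free OH at C4 of the 3,5-dimethoxy ring D | COc1cc(OC)c(Oc2cc(OC)c(Oc3cc(OCc4ccccc4)cc(OCc4ccccc4)c3Oc3cc(OC)c(O)c(OC)c3)c(OC)c2)c(OC)c1 | intermediate
17 | 2-bromo-4,6-dimethoxybenzaldehyde (source of ring E) | COc1cc(Br)c(C=O)c(OC)c1 | starting material
18 | A–E aldehyde: pentamer, ring E 3,5-dimethoxy with CHO at C6 | COc1cc(OC)c(Oc2cc(OC)c(Oc3cc(OCc4ccccc4)cc(OCc4ccccc4)c3Oc3cc(OC)c(Oc4cc(OC)cc(OC)c4C=O)c(OC)c3)c(OC)c2)c(OC)c1 | intermediate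
19 | A–E formate: formate ester of phenol 20 | COc1cc(OC)c(Oc2cc(OC)c(Oc3cc(OCc4ccccc4)cc(OCc4ccccc4)c3Oc3cc(OC)c(Oc4cc(OC)cc(OC)c4OC=O)c(OC)c3)c(OC)c2)c(OC)c1 | intermediate
20 | A–E phenol: pentamer with free OH at C6 of ring E | COc1cc(OC)c(Oc2cc(OC)c(Oc3cc(OCc4ccccc4)cc(OCc4ccccc4)c3Oc3cc(OC)c(Oc4cc(OC)cc(OC)c4O)c(OC)c3)c(OC)c2)c(OC)c1 | intermediate
21 | A–F aldehyde: hexamer, ring F 3,5-dimethoxy with CHO at C4 | COc1cc(OC)c(Oc2cc(OC)c(Oc3cc(OCc4ccccc4)cc(OCc4ccccc4)c3Oc3cc(OC)c(Oc4cc(OC)cc(OC)c4Oc4cc(OC)c(C=O)c(OC)c4)c(OC)c3)c(OC)c2)c(OC)c1 | intermediate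
22 | A–F formate: formate ester of phenol 23 | COc1cc(OC)c(Oc2cc(OC)c(Oc3cc(OCc4ccccc4)cc(OCc4ccccc4)c3Oc3cc(OC)c(Oc4cc(OC)cc(OC)c4Oc4cc(OC)c(OC=O)c(OC)c4)c(OC)c3)c(OC)c2)c(OC)c1 | intermediate
23 | A–F phenol: hexamer with free OH at C4 of ring F | COc1cc(OC)c(Oc2cc(OC)c(Oc3cc(OCc4ccccc4)cc(OCc4ccccc4)c3Oc3cc(OC)c(Oc4cc(OC)cc(OC)c4Oc4cc(OC)c(O)c(OC)c4)c(OC)c3)c(OC)c2)c(OC)c1 | intermediate
24 | heptamer tetrabenzyl ether: benzyloxy at C3 and C5 of rings C and G, methoxy at all eleven other oxygens | COc1cc(OC)c(Oc2cc(OC)c(Oc3cc(OCc4ccccc4)cc(OCc4ccccc4)c3Oc3cc(OC)c(Oc4cc(OC)cc(OC)c4Oc4cc(OC)c(Oc5cc(OCc6ccccc6)cc(OCc6ccccc6)c5)c(OC)c4)c(OC)c3)c(OC)c2)c(OC)c1 | intermediate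
25 | heptamer tetraphenol: free OH at C3 and C5 of rings C and G, eleven methyl ethers | COc1cc(OC)c(Oc2cc(OC)c(Oc3cc(O)cc(O)c3Oc3cc(OC)c(Oc4cc(OC)cc(OC)c4Oc4cc(OC)c(Oc5cc(O)cc(O)c5)c(OC)c4)c(OC)c3)c(OC)c2)c(OC)c1 | intermediate
26 | diethylcarbamoyl chloride | CCN(CC)C(Cl)=O | starting material
27 | 4,4'-dideoxy heptamer tetrakis(diethylcarbamate): OCONEt2 at C3 and C5 of rings C and G, H at C4 of both, eleven methyl ethers | COc1cc(OC)c(Oc2cc(OC)c(Oc3cc(OC(=O)N(CC)CC)cc(OC(=O)N(CC)CC)c3Oc3cc(OC)c(Oc4cc(OC)cc(OC)c4Oc4cc(OC)c(Oc5cc(OC(=O)N(CC)CC)cc(OC(=O)N(CC)CC)c5)c(OC)c4)c(OC)c3)c(OC)c2)c(OC)c1 | intermediate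
28 | dilithio species: 27 with Li at C4 of rings C and G | COc1cc(OC)c(Oc2cc(OC)c(Oc3cc(OC(=O)N(CC)CC)c([Li])c(OC(=O)N(CC)CC)c3Oc3cc(OC)c(Oc4cc(OC)cc(OC)c4Oc4cc(OC)c(Oc5cc(OC(=O)N(CC)CC)c([Li])c(OC(=O)N(CC)CC)c5)c(OC)c4)c(OC)c3)c(OC)c2)c(OC)c1 | intermediate
29 | bis(dimethyl boronate): 27 with B(OMe)2 at C4 of rings C and G | COc1cc(OC)c(Oc2cc(OC)c(Oc3cc(OC(=O)N(CC)CC)c(B(OC)OC)c(OC(=O)N(CC)CC)c3Oc3cc(OC)c(Oc4cc(OC)cc(OC)c4Oc4cc(OC)c(Oc5cc(OC(=O)N(CC)CC)c(B(OC)OC)c(OC(=O)N(CC)CC)c5)c(OC)c4)c(OC)c3)c(OC)c2)c(OC)c1 | intermediate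
30 | heptamer diol: 27 with OH at C4 of rings C and G | COc1cc(OC)c(Oc2cc(OC)c(Oc3cc(OC(=O)N(CC)CC)c(O)c(OC(=O)N(CC)CC)c3Oc3cc(OC)c(Oc4cc(OC)cc(OC)c4Oc4cc(OC)c(Oc5cc(OC(=O)N(CC)CC)c(O)c(OC(=O)N(CC)CC)c5)c(OC)c4)c(OC)c3)c(OC)c2)c(OC)c1 | intermediate
31 | undeca-O-methyl heptamer: 3,4,5-trihydroxy on rings C and G, methyl ethers on rings A, B, D, E and F | COc1cc(OC)c(Oc2cc(OC)c(Oc3cc(O)c(O)c(O)c3Oc3cc(OC)c(Oc4cc(OC)cc(OC)c4Oc4cc(OC)c(Oc5cc(O)c(O)c(O)c5)c(OC)c4)c(OC)c3)c(OC)c2)c(OC)c1 | intermediate
32 | CNP0351377.0: heptamer with seventeen free hydroxyls | Oc1cc(O)c(Oc2cc(O)c(Oc3cc(O)c(O)c(O)c3Oc3cc(O)c(Oc4cc(O)cc(O)c4Oc4cc(O)c(Oc5cc(O)c(O)c(O)c5)c(O)c4)c(O)c3)c(O)c2)c(O)c1 | target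

**Step count and risks**
Total step count: 18. Longest linear sequence: 17 steps (steps 1 to 3 and 5 to 18); step 4 is the only branch.

The three steps most likely to fail:

Step 16. Deprotonation may be unselective (metalation at a carbon flanked by only one carbamate or by two methoxy groups), the second lithiation may stay incomplete, or the aryllithium may undergo an anionic ortho-Fries shift. The carbon–metal bonds would then be made by halogen–metal exchange instead of C–H deprotonation. The fallback sets out from tetraphenol 25. Iodination with I2 and NaHCO3 in aqueous THF at 0 °C, which on resorcinols goes to the carbon between the two hydroxyls, should give the 4,4'-diiodo tetraphenol F1. Carbamoylation with four equivalents of 26 (K2CO3, MeCN, reflux) should give the 4,4'-diiodo tetracarbamate F2. Iodine–magnesium exchange with iPrMgCl·LiCl in THF at −40 °C should give the bis(arylmagnesium chloride) F3, which is trapped with B(OMe)3 as boronate 29 and oxidised with H2O2 and AcOH, so that the route is rejoined at 30.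

Step 13. The coupling of the unactivated bromide with the crowded hexamer phenoxide may stall, with reduction of the bromide or oxidation of the phenol taking over. Ring G would then be delivered as a boron reagent in an oxidative copper coupling at room temperature. The fallback sets out from bromide 8: bromine–lithium exchange (nBuLi, THF, −78 °C) gives 3,5-bis(benzyloxy)phenyllithium F4, which with B(OiPr)3 and then aqueous HCl gives 3,5-bis(benzyloxy)phenylboronic acid F5. Chan–Lam–Evans coupling of this acid with phenol 23 (Cu(OAc)2, pyridine, 4 Å molecular sieves, CH2Cl2, air, rt), a reaction known to arylate 2,6-disubstituted phenols, comes back to the route at 24.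

Step 18. Cleavage of the eleven methyl ethers may stay incomplete, and the free polyphenol may be lost to air oxidation during isolation. The product would then be captured as an ester. The fallback sets out from 31: the crude product of the BBr3 reaction is acetylated (Ac2O, pyridine, DMAP) to the heptadecaacetate F6, which is stable and can be purified on silica; acid-catalysed methanolysis (AcCl in MeOH, argon, rt to 40 °C) then releases the target, so that the route is rejoined at 32.

**Further compounds**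
F1 | step 16 | 4,4'-diiodo heptamer tetraphenol (25 with iodine at C4 of rings C and G) | COc1cc(OC)c(Oc2cc(OC)c(Oc3cc(O)c(I)c(O)c3Oc3cc(OC)c(Oc4cc(OC)cc(OC)c4Oc4cc(OC)c(Oc5cc(O)c(I)c(O)c5)c(OC)c4)c(OC)c3)c(OC)c2)c(OC)c1
F2 | step 16 | 4,4'-diiodo heptamer tetrakis(diethylcarbamate) (27 with iodine at C4 of rings C and G) | COc1cc(OC)c(Oc2cc(OC)c(Oc3cc(OC(=O)N(CC)CC)c(I)c(OC(=O)N(CC)CC)c3Oc3cc(OC)c(Oc4cc(OC)cc(OC)c4Oc4cc(OC)c(Oc5cc(OC(=O)N(CC)CC)c(I)c(OC(=O)N(CC)CC)c5)c(OC)c4)c(OC)c3)c(OC)c2)c(OC)c1
F3 | step 16 | bis(arylmagnesium chloride) (27 with MgCl at C4 of rings C and G) | COc1cc(OC)c(Oc2cc(OC)c(Oc3cc(OC(=O)N(CC)CC)c([Mg]Cl)c(OC(=O)N(CC)CC)c3Oc3cc(OC)c(Oc4cc(OC)cc(OC)c4Oc4cc(OC)c(Oc5cc(OC(=O)N(CC)CC)c([Mg]Cl)c(OC(=O)N(CC)CC)c5)c(OC)c4)c(OC)c3)c(OC)c2)c(OC)c1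
F4 | step 13 | 3,5-bis(benzyloxy)phenyllithium | [Li]c1cc(OCc2ccccc2)cc(OCc2ccccc2)c1
F5 | step 13 | 3,5-bis(benzyloxy)phenylboronic acid | OB(O)c1cc(OCc2ccccc2)cc(OCc2ccccc2)c1
F6 | step 18 | heptadecaacetate of the target | CC(=O)Oc1cc(OC(C)=O)c(Oc2cc(OC(C)=O)c(Oc3cc(OC(C)=O)c(OC(C)=O)c(OC(C)=O)c3Oc3cc(OC(C)=O)c(Oc4cc(OC(C)=O)cc(OC(C)=O)c4Oc4cc(OC(C)=O)c(Oc5cc(OC(C)=O)c(OC(C)=O)c(OC(C)=O)c5)c(OC(C)=O)c4)c(OC(C)=O)c3)c(OC(C)=O)c2)c(OC(C)=O)c1
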